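**The leftover.** The leftover of starting complex is what parts west, north and east, one charge stopped at different times.

| setting | Saturday's | Friday's | Wednesday's | west | north | east |
|---|---|---|---|---|---|---|
| starting complex | 0.82 M | 0.82 M | 1.6 M | 0.82 M | 0.82 M | 0.82 M |
| incoming ligand | 0.574 M | 0.574 M | 0.574 M | 0.574 M | 0.574 M | 0.574 M |
| leaving ligand | 0.27 M | 0.61 M | 0.41 M | 0.410 M | 0.410 M | 0.410 M |
| remark | run made earlier | run made earlier | run made earlier |  |  |  |
| time |  |  |  | 80 min | 200 min | 500 min |

| run | time / min | starting complex / % | complex with one exchanged / % | side product B / % | side product A / % | complex with two exchanged / % |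
|---|---|---|---|---|---|---|
| Saturday's | 8.00 | 84.9 | 3.5 | 11.3 | 0.3 | 0.2 |
| Saturday's | 15.0 | 75.0 | 5.5 | 18.3 | 0.6 | 0 |
| Saturday's | 25.0 | 65.2 | 8.0 | 25.7 | 0.9 | 0.3 |
| Saturday's | 30.0 | 60.7 | 10.2 | 28.3 | 1.5 | 0.4 |
| Saturday's | 40.0 | 54.2 | 10.6 | 33.2 | 2.6 | 0.5 |
| Saturday's | 50.0 | 48.0 | 11.4 | 35.9 | 3.4 | 0 |
| Friday's | 8.00 | 72.6 | 3.3 | 23.5 | 0.1 | 0.2 |
| Friday's | 15.0 | 58.9 | 5.4 | 36.4 | 0.3 | 0.2 |
| Friday's | 25.0 | 44.9 | 6.7 | 47.0 | 0.7 | 0.1 |
| Friday's | 30.0 | 39.7 | 7.6 | 50.4 | 1.2 | 0.3 |
| Friday's | 40.0 | 32.7 | 8.9 | 57.0 | 2.1 | 0 |
| Friday's | 50.0 | 27.3 | 9.3 | 60.9 | 2.1 | 0.4 |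
| Wednesday's | 4.00 | 89.1 | 2.4 | 8.6 | 0.1 | 0.1 |
| Wednesday's | 12.0 | 76.3 | 4.6 | 19.2 | 0.4 | 0 |
| Wednesday's | 20.0 | 67.3 | 7.1 | 24.7 | 0.6 | 0.3 |
| Wednesday's | 30.0 | 60.3 | 8.4 | 29.7 | 1.1 | 0 |
| Wednesday's | 50.0 | 50.6 | 10.1 | 35.5 | 2.8 | 0.4 |

(scatter of a reading: 0.3 percentage points)

- the numbers in the tables scatter by 0.3 percentage points (one standard deviation)

1. which of these there is most of at the end, counted by the starting complex in it, west (complex with one exchanged / side product B / starting complex / side product A)
2. which of these there is most of at the end, counted by the starting complex in it, north (complex with one exchanged / side product B / starting complex / side product A)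
3. which of these there is most of at the end, counted by the starting complex in it, east (complex with one exchanged / side product B / starting complex / side product A)
4. amount of the one of these that there is most of at the end, in percent of the starting complex charged, west
5. amount of the one of these that there is most of at the end, in percent of the starting complex charged, north
6. amount of the one of these that there is most of at the end, in percent of the starting complex charged, east

**Two constants.** In the readings, side product B grows with starting complex times leaving ligand, and exchange grows with starting complex times incoming ligand. Each side product B takes one leaving ligand; each exchange frees one and takes one incoming ligand. Friday's first reading gives 0.0663 /M/min for side product B. Saturday's last gives 0.00857 /M/min for exchange, a selectivity factor of 7.74.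

**Tail ratio.** Late on, this reckoning holds [leaving ligand] at a fixed fraction of [incoming ligand]: the tail ratio, the exchange constant over the difference of the constants, 0.148. Then [incoming ligand] left is (leaving charge + 2 incoming charges − starting-complex charge + leftover) / (2 + tail ratio). Side product B is the charge less the leftover less the incoming ligand used.

**What matters.** At zero leftover this gives a ceiling of 71.9 %. Multiplying the constant for side product B by 2 moves it only to 73.5 %, so the ratio needs little care. The drain to side product A does not enter this reckoning of side product B. Of any leftover, a share of 53.4 % is taken from side product B, so the leftover needs knowing.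

**Counting half-lives.** At the ceiling, the late half-life of starting complex, under both pseudo-first-order losses, is 110 min. Saturday's and Friday's leaving-ligand charges bracket the one of west, north and east, and their readings of starting complex at 50.0 min average 37.6 %. Counting onward leaves 31.1 % in west, 14.6 % in north and 2.19 % in east. Side product B then comes to 55.2 %, 64.1 % and 70.7 %.

**The forecast.** It names side product B for all three, at 53 % (49 % to 57 %), 65 % (59 % to 70 %) and 70 % (62 % to 77 %), slightly apart from the reckoning above: “Long-time stability of B is extrapolated, so the ranges widen.”

    complex with one exchanged → decomposed reagent (k = 1.30 × 10⁻⁵ /s)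
    complex with two exchanged + incoming ligand → leaving ligand + complex with three exchanged (k = 1.50 × 10⁻⁴ /M/s)
    starting complex + incoming ligand → leaving ligand + complex with one exchanged (k = 1.50 × 10⁻⁴ /M/s)
    complex with one exchanged + incoming ligand → leaving ligand + complex with two exchanged (k = 1.80 × 10⁻⁵ /M/s)
    complex with one exchanged → side product A (k = 1.40 × 10⁻⁴ /s)
    leaving ligand + starting complex → side product B (k = 0.00110 /M/s)

**At rest?** Side product B leads at 55.2 % in west, 66.4 % in north and 71.3 % in east, all inside the forecast's ranges. East's leftover of 0.89 % gives 71.4 % by the tail ratio. A neighbour of east with 1.4 M of starting complex, leftover 8.3 %, gets 59.8 % of side product B by the same ratio, and it holds 60.3 %. West is not at rest: ten times its time adds 17 percentage points of side product B, reaching 71.8 %. East, ten times as long, gains 0.54 points of side product B, and side product A reaches 24.6 %.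

All runs were generated by integration with made-up constants; noise was put on by code.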